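The cyclohexadienone ring (C1 carbonyl, C3 and C5 enols, quaternary C4) is treated as a dearomatized 2-methylphloroglucinol whose three alternating C–O carbons are one ketene carbonyl and two ynol-ether carbons. A Danheiser benzannulation expands 3-ethoxy-4-methylcyclobutenone by the two carbons of ethoxyacetylene into 3,5-diethoxy-2-methylphenol in one operation, leaving free only the hydroxyl next to the C-methyl carbon. Ortho-acylation and a para Mannich group complete the substitution, a palladium-catalysed asymmetric dearomative prenylation at the C-methyl carbon sets the quaternary stereocentre, and after hydrolysis the Mannich base transfers its methylene to the aromatic acylphloroglucinol half.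

Key step: step 2

Remark on the chemistry: the target is drawn as one enol tautomer of a β-triketone; names and CIP descriptors below refer to the tautomers drawn, so the R/S label of the ring stereocentre can change between compounds although its spatial arrangement is the same from step 5 onwards.

Step 1
Reactants: 1 propionyl chloride; 2 ethoxyacetylene (ethoxyethyne)
Product: 4 rac-3-ethoxy-4-methylcyclobut-2-en-1-one, via methylketene 3 (not isolated)
Conditions: Et3N, Et2O, 0 °C to rt, slow addition of 1 to excess 2
Reagents that add atoms: propionyl chloride CCC(Cl)=O; ethoxyacetylene C#COCC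
Why: Dehydrochlorination gives methylketene, which is trapped in a regioselective ketene–ynol ether [2+2] cycloaddition (nucleophilic CH terminus of the alkyne to the ketene carbonyl carbon) to the 3-alkoxycyclobutenone; the C4 stereocentre is racemic and is erased in step 2.

Step 2
Reactants: 4 rac-3-ethoxy-4-methylcyclobut-2-en-1-one; 2 ethoxyacetylene
Product: 9 3,5-diethoxy-2-methylphenol, via vinylketene 5 (not isolated), via alkenylcyclobutenone 6 (not isolated), via dienylketene 7 (not isolated), via cyclohexadienone 8 (not isolated)
Conditions: 2 (3 equiv), toluene, 80 °C then 110 °C, sealed tube; K2CO3, MeOH, rt work-up to cleave any aryl ester formed by ketene capture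
Reagents that add atoms: ethoxyacetylene C#COCC
Why: Thermal 4π-electrocyclic opening of the four-membered ring of 4 gives vinylketene 5, whose ketene C=C adds ethoxyacetylene in a regioselective [2+2] (ketene carbonyl carbon to the CH terminus of the ynol ether) to give 6; a second 4π opening gives dienylketene 7, and 6π closure followed by tautomerization of dienone 8 delivers phenol 9, so the four carbons of the cyclobutenone and the two alkyne carbons become the six-membered ring (net ring expansion by two). The closest known reaction is the Danheiser benzannulation of cyclobutenones with alkoxyacetylenes. The six-membered ring is closed by a thermal disrotatory 6π electrocyclization of the (3E)-dienylketene, the bond forming between the ketene carbon and the propenyl terminus. No stereocentre survives, because the methyl-bearing sp3 carbon of 8 is aromatized. The step needs the regiochemistry of the [2+2], which is secured by the polarization of ynol ether and ketene and places the only free hydroxyl next to the C-methyl carbon with ethoxy groups on the other two oxygens; reversible ring opening of 6 funnels material through the dienylketene geometry that can cyclize.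

Step 3
Reactants: 9 3,5-diethoxy-2-methylphenol; 10 hexanoyl chloride
Product: 11 1-(4,6-diethoxy-2-hydroxy-3-methylphenyl)hexan-1-one
Conditions: TiCl4, CH2Cl2, 0 °C to rt; aq. HCl work-up
Reagents that add atoms: hexanoyl chloride CCCCCC(Cl)=O
Why: Friedel–Crafts acylation delivered from the titanium phenoxide (or by Fries rearrangement of the first-formed aryl ester) should go to the free position ortho to the hydroxyl, giving the chelated ortho-hydroxy ketone in preference to the more hindered position between the two ethoxy groups.

Step 4
Reactants: 11 1-(4,6-diethoxy-2-hydroxy-3-methylphenyl)hexan-1-one; 12 N,N-dimethylmethyleneiminium iodide (Eschenmoser's salt)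
Product: 13 1-{3-[(dimethylamino)methyl]-2,4-diethoxy-6-hydroxy-5-methylphenyl}hexan-1-one
Conditions: K2CO3, MeCN, rt
Reagents that add atoms: N,N-dimethylmethyleneiminium iodide C=[N+](C)C.[I-]
Why: Mannich aminomethylation by the preformed iminium ion can only take the last free ring position, para to the phenoxide oxygen, and so blocks that carbon while installing the future methylene bridge.

Step 5
Reactants: 13 1-{3-[(dimethylamino)methyl]-2,4-diethoxy-6-hydroxy-5-methylphenyl}hexan-1-one; 14 3-methylbut-2-en-1-yl acetate (prenyl acetate)
Product: 15 (6S)-4-[(dimethylamino)methyl]-3,5-diethoxy-2-hexanoyl-6-methyl-6-(3-methylbut-2-en-1-yl)cyclohexa-2,4-dien-1-one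
Conditions: Pd2(dba)3·CHCl3 (2.5 mol %), (R,R)-DACH-phenyl Trost ligand (7.5 mol %), Cs2CO3, CH2Cl2, 0 °C to rt
Reagents that add atoms: prenyl acetate CC(C)=CCOC(C)=O
Why: Tsuji–Trost asymmetric allylic alkylation run as a phenol dearomatization: the chelated phenoxide should attack the prenyl complex formed from zerovalent palladium at its unsubstituted terminus through the C-methyl carbon, the only ortho or para carbon that is neither acylated nor blocked by the Mannich group, and the chiral ligand pocket selects the face of the planar phenoxide so that the quaternary centre forms as (S) (the (R,R) ligand is written by analogy with naphthol dearomatizations; the mirror-image ligand is used if the sense proves opposite).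

Step 6
Reactants: 15 (6S)-4-[(dimethylamino)methyl]-3,5-diethoxy-2-hexanoyl-6-methyl-6-(3-methylbut-2-en-1-yl)cyclohexa-2,4-dien-1-one
Product: 16 (4S)-6-[(dimethylamino)methyl]-2-hexanoyl-3,5-dihydroxy-4-methyl-4-(3-methylbut-2-en-1-yl)cyclohexa-2,5-dien-1-one (zwitterionic Mannich base)
Conditions: 1 M aq. HCl, THF, rt; then NaHCO3 to pH 7
Reagents that add atoms: water O
Why: Both ethoxy groups are vinylogous ester oxygens and should hydrolyse by addition of water and loss of ethanol in dilute acid, in which the protonated amine cannot eliminate, the prenyl group is untouched and the quaternary centre, having no α-hydrogen, cannot epimerize.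

Step 7
Reactants: 17 phloroglucinol; 10 hexanoyl chloride
Product: 18 1-(2,4,6-trihydroxyphenyl)hexan-1-one
Conditions: AlCl3, CH2Cl2–PhNO2, rt to 40 °C; aq. HCl work-up
Reagents that add atoms: hexanoyl chloride CCCCCC(Cl)=O
Why: Friedel–Crafts monoacylation of the symmetric triol, the first acyl group deactivating the ring against a second.

Step 8
Reactants: 18 1-(2,4,6-trihydroxyphenyl)hexan-1-one; 19 dimethyl sulfate
Product: 20 1-(2,6-dihydroxy-4-methoxyphenyl)hexan-1-one
Conditions: Me2SO4 (1.0 equiv), K2CO3 (1.0 equiv), acetone, rt
Reagents that add atoms: dimethyl sulfate COS(=O)(=O)OC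
Why: Williamson O-methylation should select the para hydroxyl, the most acidic one and the only one not hydrogen-bonded to the ketone, leaving the two chelated ortho hydroxyls free.

Step 9
Reactants: 16 (4S)-6-[(dimethylamino)methyl]-2-hexanoyl-3,5-dihydroxy-4-methyl-4-(3-methylbut-2-en-1-yl)cyclohexa-2,5-dien-1-one; 20 1-(2,6-dihydroxy-4-methoxyphenyl)hexan-1-one
Product: 22 (4S)-2-hexanoyl-3,5-dihydroxy-6-[(3-hexanoyl-2,4-dihydroxy-6-methoxyphenyl)methyl]-4-methyl-4-(3-methylbut-2-en-1-yl)cyclohexa-2,5-dien-1-one (CNP0108719.1), via methylene trione 21 (not isolated)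
Conditions: 20 (3 equiv), 1,4-dioxane, 90 °C
Reagents that add atoms: 1-(2,6-dihydroxy-4-methoxyphenyl)hexan-1-one CCCCCC(=O)c1c(O)cc(OC)cc1O
Why: Thermal loss of dimethylamine from the Mannich base gives the cross-conjugated methylene trione 21, an ortho-quinone-methide-like acceptor that should alkylate one of the two equivalent nucleophilic ring carbons of 20 (used in excess against double alkylation) in a Michael/Friedel–Crafts-type addition, the quaternary stereocentre taking no part.

Compound list
1 | propionyl chloride | CCC(Cl)=O | starting material
2 | ethoxyacetylene (ethoxyethyne) | C#COCC | starting material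
3 | methylketene (prop-1-en-1-one) | CC=C=O | intermediate (not isolated)
4 | rac-3-ethoxy-4-methylcyclobut-2-en-1-one | CCOC1=CC(=O)C1C | intermediate
5 | (3Z)-3-ethoxypenta-1,3-dien-1-one (vinylketene, methyl rotated outward) | O=C=C/C(OCC)=C/C | intermediate (not isolated)
6 | rac-3-ethoxy-4-[(1Z)-1-ethoxyprop-1-en-1-yl]cyclobut-2-en-1-one | CCOC1=CC(=O)C1/C(OCC)=C/C | intermediate (not isolated)
7 | (3E,5Z)-3,5-diethoxyhepta-1,3,5-trien-1-one (dienylketene) | O=C=C/C(OCC)=C\C(OCC)=C\C | intermediate (not isolated)
8 | rac-3,5-diethoxy-6-methylcyclohexa-2,4-dien-1-one | CCOC1=CC(=O)C(C)C(OCC)=C1 | intermediate (not isolated)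
9 | 3,5-diethoxy-2-methylphenol | Cc1c(O)cc(OCC)cc1OCC | intermediate
10 | hexanoyl chloride | CCCCCC(Cl)=O | starting material
11 | 1-(4,6-diethoxy-2-hydroxy-3-methylphenyl)hexan-1-one | CCCCCC(=O)c1c(O)c(C)c(OCC)cc1OCC | intermediate
12 | N,N-dimethylmethyleneiminium iodide (Eschenmoser's salt) | C=[N+](C)C.[I-] | starting material
13 | 1-{3-[(dimethylamino)methyl]-2,4-diethoxy-6-hydroxy-5-methylphenyl}hexan-1-one | CCCCCC(=O)c1c(O)c(C)c(OCC)c(CN(C)C)c1OCC | intermediate
14 | 3-methylbut-2-en-1-yl acetate (prenyl acetate) | CC(C)=CCOC(C)=O | starting material
15 | (6S)-4-[(dimethylamino)methyl]-3,5-diethoxy-2-hexanoyl-6-methyl-6-(3-methylbut-2-en-1-yl)cyclohexa-2,4-dien-1-one | CCCCCC(=O)C1=C(OCC)C(CN(C)C)=C(OCC)[C@](C)(CC=C(C)C)C1=O | intermediate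
16 | (4S)-6-[(dimethylamino)methyl]-2-hexanoyl-3,5-dihydroxy-4-methyl-4-(3-methylbut-2-en-1-yl)cyclohexa-2,5-dien-1-one | CCCCCC(=O)C1=C(O)[C@@](C)(CC=C(C)C)C(O)=C(CN(C)C)C1=O | intermediate
17 | phloroglucinol (benzene-1,3,5-triol) | Oc1cc(O)cc(O)c1 | starting material
18 | 1-(2,4,6-trihydroxyphenyl)hexan-1-one | CCCCCC(=O)c1c(O)cc(O)cc1O | intermediate
19 | dimethyl sulfate | COS(=O)(=O)OC | starting material
20 | 1-(2,6-dihydroxy-4-methoxyphenyl)hexan-1-one | CCCCCC(=O)c1c(O)cc(OC)cc1O | intermediate
21 | (4R)-2-hexanoyl-3-hydroxy-4-methyl-4-(3-methylbut-2-en-1-yl)-6-methylidenecyclohex-2-ene-1,5-dione | CCCCCC(=O)C1=C(O)[C@@](C)(CC=C(C)C)C(=O)C(=C)C1=O | intermediate (not isolated)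
22 | (4S)-2-hexanoyl-3,5-dihydroxy-6-[(3-hexanoyl-2,4-dihydroxy-6-methoxyphenyl)methyl]-4-methyl-4-(3-methylbut-2-en-1-yl)cyclohexa-2,5-dien-1-one (CNP0108719.1) | CCCCCC(=O)C1=C(O)[C@@](C)(CC=C(C)C)C(O)=C(Cc2c(OC)cc(O)c(C(=O)CCCCC)c2O)C1=O | target

Total step count: 9. Longest linear sequence: 7 steps (steps 1 to 6, then step 9); steps 7 and 8 form the convergent branch.

Steps most likely to fail

Step 5. The phenoxide may attack the substituted terminus of the prenyl–palladium complex, may be alkylated at oxygen, nitrogen or the para carbon without reverting, or the two faces of the phenoxide may be poorly discriminated. Fallback (from 13, back to 15): 13 is allylated instead with allyl methyl carbonate under the same Pd2(dba)3·CHCl3/Trost-ligand system, the unsubstituted allyl electrophile for which such phenol dearomatizations are best precedented, to give (6S)-4-[(dimethylamino)methyl]-3,5-diethoxy-2-hexanoyl-6-methyl-6-(prop-2-en-1-yl)cyclohexa-2,4-dien-1-one F1. Cross-metathesis of F1 (amine masked as its camphorsulfonate salt) with 2-methylbut-2-ene and the second-generation Hoveyda–Grubbs catalyst in CH2Cl2 at 40 °C should then convert the allyl into the prenyl group and give 15.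

Step 2. Capture of the vinylketene by the product phenol, or its oligomerization, may outrun the [2+2] addition to the volatile and only moderately reactive ethoxyacetylene. Fallback (from 2, back to 9): the two two-carbon units exchange roles. Ethoxyacetylene 2 is methylated (n-BuLi, THF, −78 °C; then MeI) to 1-ethoxyprop-1-yne F2, a less volatile and more nucleophilic ketenophile. F2 is heated in toluene with commercial 3-ethoxycyclobut-2-en-1-one F3, whose vinylketene has an unsubstituted terminus. The same sequence of ring opening, [2+2] addition, ring opening and 6π closure, now with the methyl group on the alkyne carbon that bonds to the ketene carbonyl carbon, should give 9 directly.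

Step 4. Substitution at the hindered ring position between two ethoxy groups may be slow, so that aminomethylation at the α-carbon of the ketone competes. Fallback (from 11, back to 13): Rieche formylation of 11 (Cl2CHOMe, TiCl4, CH2Cl2, −20 °C), with a smaller and more reactive electrophile, gives 2,6-diethoxy-3-hexanoyl-4-hydroxy-5-methylbenzaldehyde F4. Reductive amination of F4 with dimethylamine and NaBH(OAc)3 (1,2-dichloroethane, rt), selective for the aldehyde over the hindered chelated ketone, should give 13.

Further compounds
F1 | step 5 | (6S)-4-[(dimethylamino)methyl]-3,5-diethoxy-2-hexanoyl-6-methyl-6-(prop-2-en-1-yl)cyclohexa-2,4-dien-1-one | CCCCCC(=O)C1=C(OCC)C(CN(C)C)=C(OCC)[C@](C)(CC=C)C1=O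
F2 | step 2 | 1-ethoxyprop-1-yne | CC#COCC
F3 | step 2 | 3-ethoxycyclobut-2-en-1-one | CCOC1=CC(=O)C1
F4 | step 4 | 2,6-diethoxy-3-hexanoyl-4-hydroxy-5-methylbenzaldehyde | CCCCCC(=O)c1c(O)c(C)c(OCC)c(C=O)c1OCC
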